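## Retrosynthetic overview

1. Isoflavone locants are used. Rings A and C are the chromen-4-one, ring B is the 3-aryl ring (primed locants), and ring D is the 2,2-dimethylpyran fused at C4'–C5'.
2. Ring D is cut at C5'–CH and at O4'–CMe2. This is a formal [3+3] union of 3-methylbut-2-enal with the free resorcinol ring B of 7-O-allyl-2'-hydroxygenistein (C-alkenylation, ortho-quinone methide, oxa-6π closure). It adds all five missing carbons and gives water as the only by-product; the allyl cap then leaves by Tsuji–Trost transfer.
3. Enabling feature: ring B is a 4-substituted resorcinol. C5' is ortho to the free 4'-OH, para to the 2'-OH and flanked by only one oxygen, so C5' and O4' act together as a 1,3-C,O-bis-nucleophile. Ring A stays silent because its 5-OH is chelated to O=C4 and its very acidic 7-OH can be capped selectively.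
4. 2'-Hydroxygenistein comes from BBr3 cleavage of its 2',4'-dimethyl ether. That ether is made in one pot from phloroglucinol, 2,4-dimethoxyphenylacetic acid and the formyl carbon of DMF (Friedel–Crafts acylation, then Vilsmeier-type closure).
5. Ring order: A and B are bought, C is closed in step 1, D in step 4.

Key step: step 4

## Route

Step 1
Reactants: 1 phloroglucinol (benzene-1,3,5-triol); 2 2-(2,4-dimethoxyphenyl)acetic acid
Product: 4 3-(2,4-dimethoxyphenyl)-5,7-dihydroxy-4H-chromen-4-one, via deoxybenzoin 3 (not isolated)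
Conditions: BF3·OEt2 (solvent), 85 °C; then DMF, MsCl, 70 °C; H2O quench
Reagents that add atoms: N,N-dimethylformamide, CN(C)C=O
Why: Friedel–Crafts acylation of the very electron-rich phloroglucinol (three equivalent carbons) by the BF3-activated acid should give deoxybenzoin 3, whose activated CH2 is then formylated by the Vilsmeier-type reagent from DMF and MsCl so that an ortho OH closes ring C with loss of dimethylamine (one-pot deoxybenzoin route to isoflavones).

Step 2
Reactants: 4 3-(2,4-dimethoxyphenyl)-5,7-dihydroxy-4H-chromen-4-one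
Product: 5 2'-hydroxygenistein [3-(2,4-dihydroxyphenyl)-5,7-dihydroxy-4H-chromen-4-one]
Conditions: BBr3 (6 equiv), CH2Cl2, −78 °C to rt; then H2O
Reagents that add atoms: none
Why: Lewis-acid aryl methyl ether cleavage, in which BBr3 binds each ether oxygen and bromide removes the methyl group by SN2, is a standard demethylation that the chromenone core and the free phenols tolerate.

Step 3
Reactants: 5 2'-hydroxygenistein
Product: 6 3-(2,4-dihydroxyphenyl)-5-hydroxy-7-(prop-2-en-1-yloxy)-4H-chromen-4-one (7-O-allyl-2'-hydroxygenistein)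
Conditions: allyl bromide (1.05 equiv), K2CO3 (1.0 equiv), DMF, 0 °C to rt
Reagents that add atoms: allyl bromide, C=CCBr
Why: Williamson etherification under acidity control should work because the 7-OH is a vinylogous carboxylic acid and by far the most acidic phenol, so one equivalent of carbonate ionises and allylates it alone while the 5-OH is chelated and the ring B phenols stay protonated.

Step 4
Reactants: 6 7-O-allyl-2'-hydroxygenistein; 7 3-methylbut-2-enal (prenal)
Product: 9 5-hydroxy-3-(7-hydroxy-2,2-dimethyl-2H-chromen-6-yl)-7-(prop-2-en-1-yloxy)-4H-chromen-4-one (7-O-allyl-eriosemaone D), via ortho-quinone methide 8 (not isolated)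
Conditions: 7 (1.5 equiv), ethylenediammonium diacetate (H3NCH2CH2NH3)(OAc)2 (20 mol%), 4 Å MS, toluene–DMF 4:1, 110 °C
Reagents that add atoms: none
Why: The diammonium diacetate converts 7 into its iminium ion, the neutral resorcinol ring B attacks it through C5' (aldol- or Knoevenagel-type C-alkenylation, first new bond C5'–CH), and loss of the amine leaves ortho-quinone methide 8, a 1-oxatriene O=C4'–C5'=CH–CH=CMe2. Ring D then closes by a thermal disrotatory oxa-6π electrocyclisation that joins O4' to the CMe2 terminus (second new bond) and gives ring B its aromaticity back, which pulls the reversible early steps forward. The closest known reaction type is the amine-salt-catalysed formal [3+3] chromenylation of resorcinols by α,β-unsaturated aldehydes, and water is the only by-product. No stereocentre arises, because the new sp3 carbon carries two methyl groups. Ring B must react in place of ring A, and the substrate secures this because a quinone methide needs a free, ionisable OH next to the attacked carbon: O7 is allylated, and the 5-OH is tied to O=C4 by a hydrogen bond on a ring that this carbonyl group deactivates. Within ring B, C5' must win over C3', which is secured by C5' being ortho to the 4'-OH, para to the 2'-OH and flanked by one oxygen only, whereas C3' is crowded between two oxygens and no acyl group on ring B steers attack there; the small excess of 7 and the hydrogen bond from the 2'-OH to O=C4 should hold back a second annulation.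

Step 5
Reactants: 9 7-O-allyl-eriosemaone D
Product: 10 eriosemaone D [5,7-dihydroxy-3-(7-hydroxy-2,2-dimethyl-2H-chromen-6-yl)-4H-chromen-4-one]
Conditions: Pd(PPh3)4 (5 mol%), morpholine (5 equiv), THF, rt
Reagents that add atoms: none
Why: In this Tsuji–Trost deallylation zerovalent palladium ionises the unhindered allyl aryl ether (the 7-oxide is an excellent leaving group) and morpholine traps the π-allyl complex, whereas the C–O bond of ring D is tertiary, lies close to the nodal plane of its ring alkene and should not ionise, so no acid ever touches the chromene.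

## Compound list

1 | phloroglucinol (benzene-1,3,5-triol) | Oc1cc(O)cc(O)c1 | starting material
2 | 2-(2,4-dimethoxyphenyl)acetic acid | COc1ccc(CC(=O)O)c(OC)c1 | starting material
3 | 2-(2,4-dimethoxyphenyl)-1-(2,4,6-trihydroxyphenyl)ethan-1-one (deoxybenzoin) | COc1ccc(CC(=O)c2c(O)cc(O)cc2O)c(OC)c1 | intermediate
4 | 3-(2,4-dimethoxyphenyl)-5,7-dihydroxy-4H-chromen-4-one | COc1ccc(-c2coc3cc(O)cc(O)c3c2=O)c(OC)c1 | intermediate
5 | 2'-hydroxygenistein, 3-(2,4-dihydroxyphenyl)-5,7-dihydroxy-4H-chromen-4-one | O=c1c(-c2ccc(O)cc2O)coc2cc(O)cc(O)c12 | intermediate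
6 | 3-(2,4-dihydroxyphenyl)-5-hydroxy-7-(prop-2-en-1-yloxy)-4H-chromen-4-one | C=CCOc1cc(O)c2c(=O)c(-c3ccc(O)cc3O)coc2c1 | intermediate
7 | 3-methylbut-2-enal (prenal) | CC(C)=CC=O | starting material
8 | 5-hydroxy-3-[(3Z)-6-hydroxy-3-(3-methylbut-2-en-1-ylidene)-4-oxocyclohexa-1,5-dien-1-yl]-7-(prop-2-en-1-yloxy)-4H-chromen-4-one (ortho-quinone methide) | CC(C)=C/C=C1/C=C(c2coc3cc(OCC=C)cc(O)c3c2=O)C(O)=CC1=O | intermediate
9 | 5-hydroxy-3-(7-hydroxy-2,2-dimethyl-2H-chromen-6-yl)-7-(prop-2-en-1-yloxy)-4H-chromen-4-one | CC1(C)C=Cc2cc(-c3coc4cc(OCC=C)cc(O)c4c3=O)c(O)cc2O1 | intermediate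
10 | eriosemaone D, 5,7-dihydroxy-3-(7-hydroxy-2,2-dimethyl-2H-chromen-6-yl)-4H-chromen-4-one (no stereocentre) | CC1(C)C=Cc2cc(-c3coc4cc(O)cc(O)c4c3=O)c(O)cc2O1 | target

## Step count

Total step count: 5. Longest linear sequence: 5 (1 to 10).

## Steps most likely to fail

**Step 4 (key step).**
- What may go wrong: positional control on ring B may be lost, either by C–C bond formation at C3' between the two oxygens or by a second annulation through the 2'-OH. The quinone methide may also oligomerise before it cyclises.
- The fallback fixes the position with a halogen and reverses the polarity of C5'. It sets out from 2 (and uses 1) and comes back at 10.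
- Bromination of 2 with NBS in MeCN goes para to the 2-methoxy group and should give 2-(5-bromo-2,4-dimethoxyphenyl)acetic acid F1.
- F1 and 1 under the conditions of step 1 should give, through the deoxybenzoin 2-(5-bromo-2,4-dimethoxyphenyl)-1-(2,4,6-trihydroxyphenyl)ethan-1-one F2, the isoflavone 3-(5-bromo-2,4-dimethoxyphenyl)-5,7-dihydroxy-4H-chromen-4-one F3.
- BBr3 as in step 2 gives 3-(5-bromo-2,4-dihydroxyphenyl)-5,7-dihydroxy-4H-chromen-4-one F4.
- A Heck reaction of F4 with 2-methylbut-3-en-2-ol (CC(C)(O)C=C; Pd(OAc)2, P(o-tol)3, Et3N, DMF, 100 °C) places the C5 chain only where the bromine stood. It gives 3-{2,4-dihydroxy-5-[(E)-3-hydroxy-3-methylbut-1-en-1-yl]phenyl}-5,7-dihydroxy-4H-chromen-4-one F5.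
- Warming F5 with pyridinium p-toluenesulfonate in toluene expels water and closes ring D to 10.
- No cap on O7 is needed on this path, because ring A takes no part in the palladium chemistry.

**Step 3.**
- What may go wrong: chemoselectivity among the four phenols may be lost, through alkylation at O4' or double alkylation.
- The fallback protects all phenols and then unmasks one. It sets out from 5 and comes back at 6.
- Peracetylation (Ac2O, pyridine, DMAP) gives 4-[5,7-bis(acetyloxy)-4-oxo-4H-chromen-3-yl]benzene-1,3-diyl diacetate F6.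
- Thiophenol and imidazole in NMP remove only the acetate of the best leaving phenoxide and give 4-[5-(acetyloxy)-7-hydroxy-4-oxo-4H-chromen-3-yl]benzene-1,3-diyl diacetate F7.
- A Mitsunobu reaction with allyl alcohol (C=CCO; PPh3, DIAD, THF) gives 4-[5-(acetyloxy)-4-oxo-7-(prop-2-en-1-yloxy)-4H-chromen-3-yl]benzene-1,3-diyl diacetate F8.
- Methanolysis (K2CO3, MeOH, rt) then gives 6.

**Step 1.**
- What may go wrong: acylation may be incomplete, or the dimethoxyaryl unit may suffer partial ether cleavage and self-acylation in hot BF3·OEt2. The ring closure would then work on impure deoxybenzoin.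
- The fallback uses a nitrile as the acyl source and isolates the ketone. It sets out from 1 and comes back at 3.
- A Houben–Hoesch reaction of 1 with 2,4-dimethoxyphenylacetonitrile (COc1ccc(CC#N)c(OC)c1; ZnCl2, HCl gas, Et2O, 0 °C) should precipitate 2-(2,4-dimethoxyphenyl)-1-(2,4,6-trihydroxyphenyl)ethan-1-iminium chloride F9.
- Boiling water hydrolyses F9 to 3.
- Compound 3 is then purified and closed to 4 by the second half of step 1 (BF3·OEt2, DMF, MsCl).

## Further compounds

F1 | step 4 | 2-(5-bromo-2,4-dimethoxyphenyl)acetic acid | COc1cc(OC)c(CC(=O)O)cc1Br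
F2 | step 4 | 2-(5-bromo-2,4-dimethoxyphenyl)-1-(2,4,6-trihydroxyphenyl)ethan-1-one | COc1cc(OC)c(CC(=O)c2c(O)cc(O)cc2O)cc1Br
F3 | step 4 | 3-(5-bromo-2,4-dimethoxyphenyl)-5,7-dihydroxy-4H-chromen-4-one | COc1cc(OC)c(-c2coc3cc(O)cc(O)c3c2=O)cc1Br
F4 | step 4 | 3-(5-bromo-2,4-dihydroxyphenyl)-5,7-dihydroxy-4H-chromen-4-one | O=c1c(-c2cc(Br)c(O)cc2O)coc2cc(O)cc(O)c12
F5 | step 4 | 3-{2,4-dihydroxy-5-[(E)-3-hydroxy-3-methylbut-1-en-1-yl]phenyl}-5,7-dihydroxy-4H-chromen-4-one | CC(C)(O)/C=C/c1cc(-c2coc3cc(O)cc(O)c3c2=O)c(O)cc1O
F6 | step 3 | 4-[5,7-bis(acetyloxy)-4-oxo-4H-chromen-3-yl]benzene-1,3-diyl diacetate | CC(=O)Oc1ccc(-c2coc3cc(OC(C)=O)cc(OC(C)=O)c3c2=O)c(OC(C)=O)c1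
F7 | step 3 | 4-[5-(acetyloxy)-7-hydroxy-4-oxo-4H-chromen-3-yl]benzene-1,3-diyl diacetate | CC(=O)Oc1ccc(-c2coc3cc(O)cc(OC(C)=O)c3c2=O)c(OC(C)=O)c1
F8 | step 3 | 4-[5-(acetyloxy)-4-oxo-7-(prop-2-en-1-yloxy)-4H-chromen-3-yl]benzene-1,3-diyl diacetate | C=CCOc1cc(OC(C)=O)c2c(=O)c(-c3ccc(OC(C)=O)cc3OC(C)=O)coc2c1
F9 | step 1 | 2-(2,4-dimethoxyphenyl)-1-(2,4,6-trihydroxyphenyl)ethan-1-iminium chloride | COc1ccc(CC(=[NH2+])c2c(O)cc(O)cc2O)c(OC)c1.[Cl-]
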